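C1 is the ring carbonyl, C2=C3 the alkene, C4 the methoxy carbon, C5 the ring CH2 and C6 the quaternary carbon; C7 (CHMe) and C8 (CHOH–aryl) form the side chain and C9–C11 the allyl group.
Retrosynthesis cuts the six-membered ring at C1–C2 (alkenyl addition to an aldehyde) and at C3–C4 (acetylide acylation), leaving a γ-lactone ring O–C1H2–C6–C5H2–C4(=O).
C6 differs from a tertiary CH centre only by its bond to C5, and a diazoacetate on the C1 oxygen places its carbene carbon (future C5) where C6–H is reached through a five-membered transition state, so the lactone is cut at C5–C6.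
The remaining cuts are C6–C9 (lactone enolate allylation) and C7–C8 (crotylboration of 3,4-dimethoxybenzaldehyde).
Forward, C7–C8 is joined first, a cis-lactone template carries the allylation, the opened chain is closed as the C5–C6 lactone, acetylene supplies C2–C3, and the cyclohexenone ring closes last at C1–C2.
C7 and C8 come from the (Z)-crotylborane (reagent control), C6 from allylation anti to the methyl group followed by retention in the C–H insertion, and C4 from a catalyst-controlled ketone reduction.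

Key step: step 9

Remark: the (S,S) transfer-hydrogenation catalyst in step 16 is assigned by the aryl-ketone model with the C2=C3 alkene in the role of the aryl group, and hydroxy ynone 23 is drawn open-chain although it may rest as its cyclic hemiketal.

Step 1
Reactants: 1 3,4-dimethoxybenzaldehyde; 2 cis-but-2-ene
Product: 6 (1S,2R)-1-(3,4-dimethoxyphenyl)-2-methylbut-3-en-1-ol, via (Z)-crotylpotassium 3 (not isolated), via (Z)-crotyldiisopinocampheylborane 4 (not isolated), via borinate ester 5 (not isolated)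
Conditions: 2, n-BuLi, KOt-Bu, THF, −78 to −45 °C; (−)-Ipc2BOMe, −78 °C; BF3·OEt2; 1, −78 °C; then NaOH, H2O2, 0 °C to rt
Reagents that add atoms: none
Why: Brown crotylboration through a closed chair transition state, in which the Z geometry of the borane gives the syn C7–C8 pair and the isopinocampheyl groups derived from (+)-α-pinene select the aldehyde face that sets 1S,2R.

Step 2
Reactants: 6 (1S,2R)-1-(3,4-dimethoxyphenyl)-2-methylbut-3-en-1-ol
Product: 8 (1S,2R)-1-(3,4-dimethoxyphenyl)-2-methylbutane-1,4-diol, via alkyl-9-BBN adduct 7 (not isolated)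
Conditions: 9-BBN, THF, 0 °C to rt; then NaOH, H2O2
Reagents that add atoms: hydrogen peroxide, OO
Why: Anti-Markovnikov hydroboration–oxidation of the terminal alkene with a bulky borane should give the primary alcohol without touching either stereocentre.

Step 3
Reactants: 8 (1S,2R)-1-(3,4-dimethoxyphenyl)-2-methylbutane-1,4-diol
Product: 10 (4R,5S)-5-(3,4-dimethoxyphenyl)-4-methyloxolan-2-one, via lactol 9 (not isolated)
Conditions: TEMPO (cat.), PhI(OAc)2, CH2Cl2, rt
Reagents that add atoms: none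
Why: TEMPO/PhI(OAc)2 oxidative lactonisation, in which the primary alcohol is oxidised selectively, the aldehyde closes onto the benzylic hydroxyl as lactol 9 and a second oxidation gives the γ-lactone with methyl and aryl cis.

Step 4
Reactants: 10 (4R,5S)-5-(3,4-dimethoxyphenyl)-4-methyloxolan-2-one; 11 allyl bromide
Product: 13 (3R,4R,5S)-5-(3,4-dimethoxyphenyl)-4-methyl-3-(prop-2-en-1-yl)oxolan-2-one, via lithium enolate 12 (not isolated)
Conditions: LiN(i-Pr)2, THF, −78 °C; then 11, −78 to −40 °C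
Reagents that add atoms: none
Why: Lactone enolate alkylation, in which allyl bromide attacks the enolate face opposite the C7 methyl group and the aryl group cis to it, setting C6 with the allyl group trans to the methyl group (3R).

Step 5
Reactants: 13 (3R,4R,5S)-5-(3,4-dimethoxyphenyl)-4-methyl-3-(prop-2-en-1-yl)oxolan-2-one
Product: 14 (1S,2R,3R)-1-(3,4-dimethoxyphenyl)-2-methyl-3-(prop-2-en-1-yl)butane-1,4-diol
Conditions: LiAlH4, THF, 0 °C; then H2O, aq. NaOH
Reagents that add atoms: none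
Why: Hydride reduction of the lactone to the 1,4-diol frees the C1 primary alcohol and leaves the three stereocentres and the alkene untouched.

Step 6
Reactants: 14 (1S,2R,3R)-1-(3,4-dimethoxyphenyl)-2-methyl-3-(prop-2-en-1-yl)butane-1,4-diol; 15 bromoacetyl bromide
Product: 16 (2R,3R,4S)-4-(3,4-dimethoxyphenyl)-4-hydroxy-3-methyl-2-(prop-2-en-1-yl)butyl bromoacetate
Conditions: 15 (1.05 equiv), NaHCO3, MeCN, 0 °C
Reagents that add atoms: none
Why: Chemoselective O-acylation, in which the primary C1 hydroxyl should react with one equivalent of the acid bromide well before the hindered secondary benzylic hydroxyl.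

Step 7
Reactants: 16 (2R,3R,4S)-4-(3,4-dimethoxyphenyl)-4-hydroxy-3-methyl-2-(prop-2-en-1-yl)butyl bromoacetate
Product: 17 (2R,3R,4S)-4-[(tert-butyldimethylsilyl)oxy]-4-(3,4-dimethoxyphenyl)-3-methyl-2-(prop-2-en-1-yl)butyl bromoacetate
Conditions: TBSOTf, 2,6-lutidine, CH2Cl2, −78 to 0 °C
Reagents that add atoms: tert-butyldimethylsilyl trifluoromethanesulfonate, CC(C)(C)[Si](C)(C)OS(=O)(=O)C(F)(F)F
Why: Silylation with a silyl triflate and a hindered pyridine base should cap the hindered benzylic alcohol at low temperature without attacking the bromoacetate, and the ether blocks O–H insertion in step 9.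

Step 8
Reactants: 17 (2R,3R,4S)-4-[(tert-butyldimethylsilyl)oxy]-4-(3,4-dimethoxyphenyl)-3-methyl-2-(prop-2-en-1-yl)butyl bromoacetate
Product: 19 (2R,3R,4S)-4-[(tert-butyldimethylsilyl)oxy]-4-(3,4-dimethoxyphenyl)-3-methyl-2-(prop-2-en-1-yl)butyl diazoacetate, via ditosylhydrazinoacetate 18 (not isolated)
Conditions: TsNHNHTs, DBU, THF, 0 °C
Reagents that add atoms: N,N'-ditosylhydrazine, Cc1ccc(cc1)S(=O)(=O)NNS(=O)(=O)c1ccc(C)cc1
Why: Diazoacetate formation from a bromoacetate with N,N'-ditosylhydrazine, in which N-alkylation to 18 and two base-induced losses of sulfinate give the diazo ester under conditions that spare the silyl ether and the alkene.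

Step 9
Reactants: 19 (2R,3R,4S)-4-[(tert-butyldimethylsilyl)oxy]-4-(3,4-dimethoxyphenyl)-3-methyl-2-(prop-2-en-1-yl)butyl diazoacetate
Product: 20 (4S)-4-{(1S,2R)-1-[(tert-butyldimethylsilyl)oxy]-1-(3,4-dimethoxyphenyl)propan-2-yl}-4-(prop-2-en-1-yl)oxolan-2-one
Conditions: Rh2(OAc)4 (1 mol%), CH2Cl2, reflux, slow addition of 19 at high dilution
Reagents that add atoms: none
Why: Dirhodium tetraacetate binds the diazo carbon, dinitrogen leaves, and the electrophilic metal carbene inserts into the tertiary C6–H bond through a concerted three-centre transition state. The closest known reaction type is the dirhodium-catalysed intramolecular C–H insertion of alkyl diazoacetates, which gives γ-butyrolactones. The lactone closes by 1,5-insertion to a five-membered ring (carbene carbon C5, carbonyl C4, ester oxygen, C1, C6) with C5–C6 as the new bond. C6 becomes quaternary with retention, because C5 enters on the face that the hydrogen vacates, so its configuration is the one set by the allylation in step 4. The step needs insertion at C6–H in preference to C7–H, the C9 and C1 hydrogens, the alkene and the arene. Because C1 is a CH2 group, C6–H is the only C–H bond at the 1,5-position and is the electron-rich tertiary kind, cyclopropanation of the allyl group would need a seven-membered lactone, and slow addition keeps carbene dimerisation and intermolecular attack on the arene down.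

Step 10
Reactants: 20 (4S)-4-{(1S,2R)-1-[(tert-butyldimethylsilyl)oxy]-1-(3,4-dimethoxyphenyl)propan-2-yl}-4-(prop-2-en-1-yl)oxolan-2-one; 21 ethynyltrimethylsilane
Product: 23 (5S,6R,7S)-7-[(tert-butyldimethylsilyl)oxy]-7-(3,4-dimethoxyphenyl)-5-(hydroxymethyl)-6-methyl-5-(prop-2-en-1-yl)-1-(trimethylsilyl)hept-1-yn-3-one, via lithium trimethylsilylacetylide 22 (not isolated)
Conditions: 21, n-BuLi, THF, −78 °C; then 20, −78 °C; AcOH
Reagents that add atoms: none
Why: Acylation of a lithium acetylide by a lactone, in which the tetrahedral lithium hemiketal is stable at −78 °C and blocks a second addition, so one acetylide (C2–C3) is joined to C4 and C1 is released as the primary alcohol.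

Step 11
Reactants: 23 (5S,6R,7S)-7-[(tert-butyldimethylsilyl)oxy]-7-(3,4-dimethoxyphenyl)-5-(hydroxymethyl)-6-methyl-5-(prop-2-en-1-yl)-1-(trimethylsilyl)hept-1-yn-3-one
Product: 24 (2S)-2-{(1S,2R)-1-[(tert-butyldimethylsilyl)oxy]-1-(3,4-dimethoxyphenyl)propan-2-yl}-4-oxo-2-(prop-2-en-1-yl)-6-(trimethylsilyl)hex-5-ynal
Conditions: Dess–Martin periodinane, CH2Cl2, rt
Reagents that add atoms: none
Why: Dess–Martin oxidation of the primary neopentyl alcohol should give the non-enolisable C1 aldehyde while the ynone, the silyl groups and the alkene stay inert.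

Step 12
Reactants: 24 (2S)-2-{(1S,2R)-1-[(tert-butyldimethylsilyl)oxy]-1-(3,4-dimethoxyphenyl)propan-2-yl}-4-oxo-2-(prop-2-en-1-yl)-6-(trimethylsilyl)hex-5-ynal
Product: 25 (2S)-2-{(1S,2R)-1-[(tert-butyldimethylsilyl)oxy]-1-(3,4-dimethoxyphenyl)propan-2-yl}-4-oxo-2-(prop-2-en-1-yl)hex-5-ynal
Conditions: Na2B4O7·10H2O (cat.), MeOH/H2O, rt
Reagents that add atoms: none
Why: Base-catalysed protodesilylation, in which the activated alkynyl–silicon bond of a silyl ynone is cleaved by borate in aqueous methanol under conditions too mild to remove the silyl ether or to add methanol to the ynone.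

Step 13
Reactants: 25 (2S)-2-{(1S,2R)-1-[(tert-butyldimethylsilyl)oxy]-1-(3,4-dimethoxyphenyl)propan-2-yl}-4-oxo-2-(prop-2-en-1-yl)hex-5-ynal
Product: 26 (2S,5Z)-2-{(1S,2R)-1-[(tert-butyldimethylsilyl)oxy]-1-(3,4-dimethoxyphenyl)propan-2-yl}-6-iodo-4-oxo-2-(prop-2-en-1-yl)hex-5-enal
Conditions: NaI, AcOH, rt, dark
Reagents that add atoms: sodium iodide, [Na+].[I-]
Why: Conjugate hydroiodination of the ynone, in which iodide adds to C2 and the allenol is protonated anti, should give the (Z)-β-iodoenone under kinetic control.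

Step 14
Reactants: 26 (2S,5Z)-2-{(1S,2R)-1-[(tert-butyldimethylsilyl)oxy]-1-(3,4-dimethoxyphenyl)propan-2-yl}-6-iodo-4-oxo-2-(prop-2-en-1-yl)hex-5-enal
Product: 27 (5S)-5-{(1S,2R)-1-[(tert-butyldimethylsilyl)oxy]-1-(3,4-dimethoxyphenyl)propan-2-yl}-4-hydroxy-5-(prop-2-en-1-yl)cyclohex-2-en-1-one (both C4 epimers)
Conditions: CrCl2, NiCl2 (cat.), DMSO, rt
Reagents that add atoms: none
Why: Intramolecular Nozaki–Hiyama–Kishi reaction, in which the alkenylchromium species formed at C2 adds to the C1 aldehyde in preference to the ketone and closes the six-membered ring at C1–C2; the new carbinol centre need not be controlled because it is oxidised next.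

Step 15
Reactants: 27 (5S)-5-{(1S,2R)-1-[(tert-butyldimethylsilyl)oxy]-1-(3,4-dimethoxyphenyl)propan-2-yl}-4-hydroxy-5-(prop-2-en-1-yl)cyclohex-2-en-1-one
Product: 28 (5S)-5-{(1S,2R)-1-[(tert-butyldimethylsilyl)oxy]-1-(3,4-dimethoxyphenyl)propan-2-yl}-5-(prop-2-en-1-yl)cyclohex-2-ene-1,4-dione
Conditions: Dess–Martin periodinane, CH2Cl2, rt
Reagents that add atoms: none
Why: Dess–Martin oxidation of the allylic alcohol gives the cyclohex-2-ene-1,4-dione, which puts the C1 carbonyl in place and removes the uncontrolled carbinol centre.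

Step 16
Reactants: 28 (5S)-5-{(1S,2R)-1-[(tert-butyldimethylsilyl)oxy]-1-(3,4-dimethoxyphenyl)propan-2-yl}-5-(prop-2-en-1-yl)cyclohex-2-ene-1,4-dione
Product: 29 (4S,6S)-6-{(1S,2R)-1-[(tert-butyldimethylsilyl)oxy]-1-(3,4-dimethoxyphenyl)propan-2-yl}-4-hydroxy-6-(prop-2-en-1-yl)cyclohex-2-en-1-one
Conditions: RuCl[(S,S)-TsDPEN](p-cymene) (cat.), KOH (cat.), i-PrOH, rt
Reagents that add atoms: none
Why: Noyori asymmetric transfer hydrogenation, which should reduce only the C4 carbonyl because the C1 carbonyl is shielded by the quaternary C6, and which tells the alkenyl flank from the alkyl flank so that the (S,S) ligand is expected to give 4S.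

Step 17
Reactants: 29 (4S,6S)-6-{(1S,2R)-1-[(tert-butyldimethylsilyl)oxy]-1-(3,4-dimethoxyphenyl)propan-2-yl}-4-hydroxy-6-(prop-2-en-1-yl)cyclohex-2-en-1-one
Product: 30 (4S,6S)-6-{(1S,2R)-1-[(tert-butyldimethylsilyl)oxy]-1-(3,4-dimethoxyphenyl)propan-2-yl}-4-methoxy-6-(prop-2-en-1-yl)cyclohex-2-en-1-one
Conditions: Me3OBF4, 1,8-bis(dimethylamino)naphthalene, 4 Å MS, CH2Cl2, rt
Reagents that add atoms: trimethyloxonium tetrafluoroborate, C[O+](C)C.F[B-](F)(F)F
Why: O-Methylation with Meerwein's salt and a non-nucleophilic proton scavenger avoids strong base, so the γ-hydroxy enone should be methylated without enolisation or epimerisation at C4.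

Step 18
Reactants: 30 (4S,6S)-6-{(1S,2R)-1-[(tert-butyldimethylsilyl)oxy]-1-(3,4-dimethoxyphenyl)propan-2-yl}-4-methoxy-6-(prop-2-en-1-yl)cyclohex-2-en-1-one
Product: 31 (4S,6S)-6-[(1S,2R)-1-(3,4-dimethoxyphenyl)-1-hydroxypropan-2-yl]-4-methoxy-6-(prop-2-en-1-yl)cyclohex-2-en-1-one
Conditions: TBAF, AcOH, THF, rt
Reagents that add atoms: none
Why: Fluoride cleavage of the silyl ether, buffered with acetic acid to protect the enone and the C4 centre, frees the C8 alcohol and should give the target.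

Compound list
1 | 3,4-dimethoxybenzaldehyde | COc1ccc(C=O)cc1OC | starting material
2 | cis-but-2-ene | C/C=C\C | starting material
3 | (Z)-but-2-en-1-ylpotassium | C/C=C\C[K] | intermediate (not isolated)
4 | B-[(Z)-but-2-en-1-yl]diisopinocampheylborane, isopinocampheyl groups from (+)-α-pinene | C/C=C\CB([C@@H]1C[C@@H]2C[C@H]([C@H]1C)C2(C)C)[C@@H]1C[C@@H]2C[C@H]([C@H]1C)C2(C)C | intermediate (not isolated)
5 | diisopinocampheylborinate ester of 6 | C=C[C@@H](C)[C@H](OB([C@@H]1C[C@@H]2C[C@H]([C@H]1C)C2(C)C)[C@@H]1C[C@@H]2C[C@H]([C@H]1C)C2(C)C)c1ccc(OC)c(OC)c1 | intermediate (not isolated)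
6 | (1S,2R)-1-(3,4-dimethoxyphenyl)-2-methylbut-3-en-1-ol | C=C[C@@H](C)[C@H](O)c1ccc(OC)c(OC)c1 | intermediate
7 | B-[(3R,4S)-4-(3,4-dimethoxyphenyl)-4-hydroxy-3-methylbutyl]-9-borabicyclo[3.3.1]nonane | B1(CC[C@@H](C)[C@H](O)c2ccc(OC)c(OC)c2)C2CCCC1CCC2 | intermediate (not isolated)
8 | (1S,2R)-1-(3,4-dimethoxyphenyl)-2-methylbutane-1,4-diol | OCC[C@@H](C)[C@H](O)c1ccc(OC)c(OC)c1 | intermediate
9 | (4R,5S)-5-(3,4-dimethoxyphenyl)-4-methyloxolan-2-ol (lactol, both anomers) | OC1C[C@@H](C)[C@@H](c2ccc(OC)c(OC)c2)O1 | intermediate (not isolated)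
10 | (4R,5S)-5-(3,4-dimethoxyphenyl)-4-methyloxolan-2-one | O=C1C[C@@H](C)[C@@H](c2ccc(OC)c(OC)c2)O1 | intermediate
11 | allyl bromide | C=CCBr | starting material
12 | lithium enolate of 10 | [Li+].[O-]C1=C[C@@H](C)[C@@H](c2ccc(OC)c(OC)c2)O1 | intermediate (not isolated)
13 | (3R,4R,5S)-5-(3,4-dimethoxyphenyl)-4-methyl-3-(prop-2-en-1-yl)oxolan-2-one | O=C1[C@H](CC=C)[C@@H](C)[C@@H](c2ccc(OC)c(OC)c2)O1 | intermediate
14 | (1S,2R,3R)-1-(3,4-dimethoxyphenyl)-2-methyl-3-(prop-2-en-1-yl)butane-1,4-diol | OC[C@H](CC=C)[C@@H](C)[C@H](O)c1ccc(OC)c(OC)c1 | intermediate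
15 | bromoacetyl bromide | BrCC(Br)=O | starting material
16 | (2R,3R,4S)-4-(3,4-dimethoxyphenyl)-4-hydroxy-3-methyl-2-(prop-2-en-1-yl)butyl bromoacetate | BrCC(=O)OC[C@H](CC=C)[C@@H](C)[C@H](O)c1ccc(OC)c(OC)c1 | intermediate
17 | (2R,3R,4S)-4-[(tert-butyldimethylsilyl)oxy]-4-(3,4-dimethoxyphenyl)-3-methyl-2-(prop-2-en-1-yl)butyl bromoacetate | BrCC(=O)OC[C@H](CC=C)[C@@H](C)[C@H](O[Si](C)(C)C(C)(C)C)c1ccc(OC)c(OC)c1 | intermediate
18 | (2R,3R,4S)-4-[(tert-butyldimethylsilyl)oxy]-4-(3,4-dimethoxyphenyl)-3-methyl-2-(prop-2-en-1-yl)butyl [N,N'-bis(4-methylbenzenesulfonyl)hydrazinyl]acetate | Cc1ccc(cc1)S(=O)(=O)NN(CC(=O)OC[C@H](CC=C)[C@@H](C)[C@H](O[Si](C)(C)C(C)(C)C)c1ccc(OC)c(OC)c1)S(=O)(=O)c1ccc(C)cc1 | intermediate (not isolated)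
19 | (2R,3R,4S)-4-[(tert-butyldimethylsilyl)oxy]-4-(3,4-dimethoxyphenyl)-3-methyl-2-(prop-2-en-1-yl)butyl diazoacetate | [N-]=[N+]=CC(=O)OC[C@H](CC=C)[C@@H](C)[C@H](O[Si](C)(C)C(C)(C)C)c1ccc(OC)c(OC)c1 | intermediate
20 | (4S)-4-{(1S,2R)-1-[(tert-butyldimethylsilyl)oxy]-1-(3,4-dimethoxyphenyl)propan-2-yl}-4-(prop-2-en-1-yl)oxolan-2-one | O=C1C[C@@](CC=C)([C@@H](C)[C@H](O[Si](C)(C)C(C)(C)C)c2ccc(OC)c(OC)c2)CO1 | intermediate
21 | ethynyltrimethylsilane | C#C[Si](C)(C)C | starting material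
22 | lithium (trimethylsilyl)acetylide | [Li]C#C[Si](C)(C)C | intermediate (not isolated)
23 | (5S,6R,7S)-7-[(tert-butyldimethylsilyl)oxy]-7-(3,4-dimethoxyphenyl)-5-(hydroxymethyl)-6-methyl-5-(prop-2-en-1-yl)-1-(trimethylsilyl)hept-1-yn-3-one | OC[C@](CC=C)([C@@H](C)[C@H](O[Si](C)(C)C(C)(C)C)c1ccc(OC)c(OC)c1)CC(=O)C#C[Si](C)(C)C | intermediate
24 | (2S)-2-{(1S,2R)-1-[(tert-butyldimethylsilyl)oxy]-1-(3,4-dimethoxyphenyl)propan-2-yl}-4-oxo-2-(prop-2-en-1-yl)-6-(trimethylsilyl)hex-5-ynal | O=C[C@](CC=C)([C@@H](C)[C@H](O[Si](C)(C)C(C)(C)C)c1ccc(OC)c(OC)c1)CC(=O)C#C[Si](C)(C)C | intermediate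
25 | (2S)-2-{(1S,2R)-1-[(tert-butyldimethylsilyl)oxy]-1-(3,4-dimethoxyphenyl)propan-2-yl}-4-oxo-2-(prop-2-en-1-yl)hex-5-ynal | O=C[C@](CC=C)([C@@H](C)[C@H](O[Si](C)(C)C(C)(C)C)c1ccc(OC)c(OC)c1)CC(=O)C#C | intermediate
26 | (2S,5Z)-2-{(1S,2R)-1-[(tert-butyldimethylsilyl)oxy]-1-(3,4-dimethoxyphenyl)propan-2-yl}-6-iodo-4-oxo-2-(prop-2-en-1-yl)hex-5-enal | O=C[C@](CC=C)([C@@H](C)[C@H](O[Si](C)(C)C(C)(C)C)c1ccc(OC)c(OC)c1)CC(=O)/C=C\I | intermediate
27 | (5S)-5-{(1S,2R)-1-[(tert-butyldimethylsilyl)oxy]-1-(3,4-dimethoxyphenyl)propan-2-yl}-4-hydroxy-5-(prop-2-en-1-yl)cyclohex-2-en-1-one (both C4 epimers) | OC1C=CC(=O)C[C@@]1(CC=C)[C@@H](C)[C@H](O[Si](C)(C)C(C)(C)C)c2ccc(OC)c(OC)c2 | intermediate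
28 | (5S)-5-{(1S,2R)-1-[(tert-butyldimethylsilyl)oxy]-1-(3,4-dimethoxyphenyl)propan-2-yl}-5-(prop-2-en-1-yl)cyclohex-2-ene-1,4-dione | O=C1C=CC(=O)C[C@@]1(CC=C)[C@@H](C)[C@H](O[Si](C)(C)C(C)(C)C)c2ccc(OC)c(OC)c2 | intermediate
29 | (4S,6S)-6-{(1S,2R)-1-[(tert-butyldimethylsilyl)oxy]-1-(3,4-dimethoxyphenyl)propan-2-yl}-4-hydroxy-6-(prop-2-en-1-yl)cyclohex-2-en-1-one | C=CC[C@@]1([C@@H](C)[C@H](O[Si](C)(C)C(C)(C)C)c2ccc(OC)c(OC)c2)C[C@H](O)C=CC1=O | intermediate
30 | (4S,6S)-6-{(1S,2R)-1-[(tert-butyldimethylsilyl)oxy]-1-(3,4-dimethoxyphenyl)propan-2-yl}-4-methoxy-6-(prop-2-en-1-yl)cyclohex-2-en-1-one | C=CC[C@@]1([C@@H](C)[C@H](O[Si](C)(C)C(C)(C)C)c2ccc(OC)c(OC)c2)C[C@H](OC)C=CC1=O | intermediate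
31 | (4S,6S)-6-[(1S,2R)-1-(3,4-dimethoxyphenyl)-1-hydroxypropan-2-yl]-4-methoxy-6-(prop-2-en-1-yl)cyclohex-2-en-1-one | C=CC[C@@]1([C@@H](C)[C@H](O)c2ccc(OC)c(OC)c2)C[C@H](OC)C=CC1=O | target

Total step count: 18. Longest linear sequence: 18 steps, from 3,4-dimethoxybenzaldehyde (1) to 31.

Steps most likely to fail

Step 9. The acceptor-only carbene may be lost to dimerisation, or may attack the electron-rich arene or other C–H bonds before it finds C6–H. The fallback keeps the C5–C6 disconnection but uses a diazomalonate, whose more discriminating carbene is the usual choice for tertiary C–H insertion. It sets out from diol 14. Acylation of the primary hydroxyl with methyl 3-chloro-3-oxopropanoate (NaHCO3, MeCN, 0 °C) would give the mixed malonate F1, and silylation (TBSOTf, 2,6-lutidine) the silyl ether F2. Diazo transfer (4-acetamidobenzenesulfonyl azide, Et3N, MeCN) would give the diazomalonate F3, and Rh2(OAc)4 in refluxing CH2Cl2 should close it to the α-methoxycarbonyl lactone F4. Krapcho demethoxycarbonylation (LiCl, wet DMSO, 140 °C) returns to the route at lactone 20.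

Step 14. The alkenylchromium intermediate may add too slowly to the α-quaternary aldehyde, so that protodeiodination or Z-to-E isomerisation of the iodoenone takes over. The fallback closes the same C1–C2 bond by acylation instead of carbonyl addition and sets out from 26. Pinnick oxidation (NaClO2, NaH2PO4, 2-methylbut-2-ene, t-BuOH/H2O) would give the carboxylic acid F5, and 2,2'-dipyridyl disulfide with PPh3 the S-pyridin-2-yl thioester F6. Nickel-catalysed reductive coupling of the alkenyl iodide with the thioester (NiBr2(dtbbpy) cat., Cp2ZrCl2, Zn, DMI, rt), a known ketone synthesis, should close the ring directly to ene-dione 28, so that step 15 is not needed.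

Step 16. Hydride delivery to C4 may show poor or reversed facial selectivity if the bias of the quaternary C6 opposes the catalyst. The fallback accepts the epimer that forms cleanly and inverts it; it sets out from 28. Reduction with the antipodal (R,R) catalyst, or with NaBH4 and CeCl3·7H2O in MeOH at −78 °C, would give the C4-epimeric alcohol F7. Mitsunobu reaction (4-nitrobenzoic acid, PPh3, DIAD, THF) inverts C4 to the 4-nitrobenzoate F8, and methanolysis (K2CO3, MeOH, 0 °C) returns to the route at 29.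

Further compounds
F1 | step 9 | (2R,3R,4S)-4-(3,4-dimethoxyphenyl)-4-hydroxy-3-methyl-2-(prop-2-en-1-yl)butyl methyl malonate | COC(=O)CC(=O)OC[C@H](CC=C)[C@@H](C)[C@H](O)c1ccc(OC)c(OC)c1
F2 | step 9 | (2R,3R,4S)-4-[(tert-butyldimethylsilyl)oxy]-4-(3,4-dimethoxyphenyl)-3-methyl-2-(prop-2-en-1-yl)butyl methyl malonate | COC(=O)CC(=O)OC[C@H](CC=C)[C@@H](C)[C@H](O[Si](C)(C)C(C)(C)C)c1ccc(OC)c(OC)c1
F3 | step 9 | (2R,3R,4S)-4-[(tert-butyldimethylsilyl)oxy]-4-(3,4-dimethoxyphenyl)-3-methyl-2-(prop-2-en-1-yl)butyl methyl diazomalonate | COC(=O)C(=[N+]=[N-])C(=O)OC[C@H](CC=C)[C@@H](C)[C@H](O[Si](C)(C)C(C)(C)C)c1ccc(OC)c(OC)c1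
F4 | step 9 | methyl (4R)-4-{(1S,2R)-1-[(tert-butyldimethylsilyl)oxy]-1-(3,4-dimethoxyphenyl)propan-2-yl}-2-oxo-4-(prop-2-en-1-yl)oxolane-3-carboxylate (both C3 epimers; quaternary carbon arranged as in 20) | COC(=O)C1C(=O)OC[C@]1(CC=C)[C@@H](C)[C@H](O[Si](C)(C)C(C)(C)C)c2ccc(OC)c(OC)c2
F5 | step 14 | (2S,5Z)-2-{(1S,2R)-1-[(tert-butyldimethylsilyl)oxy]-1-(3,4-dimethoxyphenyl)propan-2-yl}-6-iodo-4-oxo-2-(prop-2-en-1-yl)hex-5-enoic acid | OC(=O)[C@](CC=C)([C@@H](C)[C@H](O[Si](C)(C)C(C)(C)C)c1ccc(OC)c(OC)c1)CC(=O)/C=C\I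
F6 | step 14 | S-pyridin-2-yl (2S,5Z)-2-{(1S,2R)-1-[(tert-butyldimethylsilyl)oxy]-1-(3,4-dimethoxyphenyl)propan-2-yl}-6-iodo-4-oxo-2-(prop-2-en-1-yl)hex-5-enethioate | O=C(Sc1ccccn1)[C@](CC=C)([C@@H](C)[C@H](O[Si](C)(C)C(C)(C)C)c1ccc(OC)c(OC)c1)CC(=O)/C=C\I
F7 | step 16 | (4R,6S)-6-{(1S,2R)-1-[(tert-butyldimethylsilyl)oxy]-1-(3,4-dimethoxyphenyl)propan-2-yl}-4-hydroxy-6-(prop-2-en-1-yl)cyclohex-2-en-1-one | C=CC[C@@]1([C@@H](C)[C@H](O[Si](C)(C)C(C)(C)C)c2ccc(OC)c(OC)c2)C[C@@H](O)C=CC1=O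
F8 | step 16 | (1S,5S)-5-{(1S,2R)-1-[(tert-butyldimethylsilyl)oxy]-1-(3,4-dimethoxyphenyl)propan-2-yl}-4-oxo-5-(prop-2-en-1-yl)cyclohex-2-en-1-yl 4-nitrobenzoate | C=CC[C@@]1([C@@H](C)[C@H](O[Si](C)(C)C(C)(C)C)c2ccc(OC)c(OC)c2)C[C@H](OC(=O)c2ccc(cc2)[N+](=O)[O-])C=CC1=O
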